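G stood at 49.3% in this flask at 5.00 h and had sunk to 39.2% by 10.0 h, but the questions for whoever takes over the bench concern Q, which comes and goes much earlier.

- delta: J 0.50 M; E 1.5 equiv; D 1.2 equiv (fed, over 6.0 h); the very flask that is asked about, followed so far; the fed solution adds 0.20 times the starting volume
- flask: J 0.50 M; E 1.50 equiv; D 1.20 equiv (fed, over 6.0 h); time 20 h; the fed solution adds 0.20 times the starting volume

delta run (percent of the J charged)

| time / h | Q / % | G / % |
|---|---|---|
| 0.250 | 5.9 | 1.8 |
| 0.500 | 13.4 | 9.5 |
| 1.00 | 17.0 | 19.6 |
| 2.50 | 9.7 | 41.4 |
| 5.00 | 2.9 | 49.3 |
| 10.0 | 0 | 39.2 |

(standard deviation of a reading: 1 percentage point)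

* the moment within 20 h at which there is most Q
* the amount of Q, in percent of the J charged, at that time
* earliest time at which at least nineteen twentieths of that best amount are there
* latest time at which they still are

- every charge counts on the volume at the start, and the solution that is fed holds the whole dose

I followed one molecule. As J it waits to become Q, and as Q it waits for a way out. I took the late fall of the Q readings, from 2.50 h to 5.00 h, as Q following J down, which gave an entry rate of 0.483 /h, a reading that carries the scatter of small values. By that rate I reckoned 29.9% of the J left at 2.50 h. Setting cQ/cJ there equal to the entry rate over the difference of the two rates gave 1.97 /h. I called this the exit rate, the chance per hour that a molecule of Q is taken away.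

My exit rate was faster than my entry rate, so I took entry as the rate-limiting step. Holding both rates steady, I expected the most Q at ln(exit/entry)/(exit − entry), which is 0.945 h, with 15.5% of the J charged. After the peak I expected the amount of Q to sink at the slower rate, so I expected the late edge of the window to lie further from the peak than the early edge. Leave the D feed as it runs, since I read the exit rate at that dose.

The forecast, higher than my reckoning, gave 17.5% at 0.87 h and a window from 0.67 h to 1.1 h, on this ground: “Q peaks when its formation rate falls to the rate of consumption”. The flask gave 15.2% at 0.984 h, with the window open from 0.674 h to 1.40 h.

    E + G → X (k = 0.190 /M/h)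
    D + Q → L (k = 3.80 /M/h)
    E + Q → G (k = 2.60 /M/h)
    J → Q (k = 0.470 /h)

In this flask the exit rate of 1.97 /h had put the peak at 15.5%, and it stood at 15.2%. Both ways out of Q run with a concentration, through E and through D, and both charges count in equivalents. So for the neighbour flask with 1.2 M of J, I multiplied the exit rate by 2.40, to 4.73 /h, and kept the entry at 0.483 /h. The same reckoning then put its peak at 7.88%, and that neighbour flask gave 7.82%.

The earlier runs and the new flask were generated by integration for an exercise; scatter was added.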